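At 15.0 min cedar still holds 55.7% of its starting material, yet its target rose by 3.1 percentage points in the last 5.00 min. A stall with that much feed left looks to me like a catalyst wearing out, so I treat the catalyst as a battery. Elm ends at 120 s with 18.6%, still climbing, so the plateau has to come from cedar, which is this same flask followed so far.

| flask | starting material | second substrate | coupling partner | free catalyst | added ligand | temperature | remark | time |
|---|---|---|---|---|---|---|---|---|
| cedar | 2 mM | 4 mM | 4 mM | 1.6 µM | 4.3 µM | 80 °C | the very flask that is asked about, followed so far |  |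
| elm | 3 mM | 4 mM | 4 mM | 1.6 µM | 4.3 µM | 75 °C | run made earlier |  |
| flask | 2.0 mM | 4.00 mM | 4.00 mM | 1.6 µM | 4.3 µM | 80 °C |  | 20 min |

cedar run (percent of the starting material charged)

| time / min | target / % | starting material / % |
|---|---|---|
| 1.33 | 19.0 | 81.1 |
| 2.00 | 24.1 | 75.6 |
| 3.00 | 28.8 | 71.6 |
| 5.00 | 36.1 | 65.9 |
| 6.00 | 39.6 | 61.9 |
| 10.0 | 41.7 | 58.6 |
| 15.0 | 44.8 | 55.7 |

elm run (percent of the starting material charged)

| time / s | target / % | starting material / % |
|---|---|---|
| 10.0 | 2.0 | 98.0 |
| 20.0 | 2.9 | 93.5 |
| 30.0 | 5.4 | 93.3 |
| 50.0 | 8.9 | 89.4 |
| 80.0 | 13.5 | 86.0 |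
| 90.0 | 15.1 | 84.2 |
| 120 | 18.6 | 82.9 |

(scatter of a reading: 1 percentage point)

- Sunday's: at 20 min take out 90% of the target then present, then wait 20 min
- Tuesday's: at 20 min add free catalyst, 100% of the amount charged, then wait 20 min
- Friday's: at 20 min raise the temperature by 10 K, then wait 20 min
- Wednesday's: change nothing and wait 20 min more
- Monday's: at 20 min add coupling partner, 100% of the amount charged, then wait 20 min

- removed target is counted in
- additions bring no volume worth counting

- target, in percent of the starting material first charged, at 20 min
- which option adds most target ("none" when 2 percentage points or less is all one gets) (Sunday's / Tuesday's / Friday's / Wednesday's / Monday's / none)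
- target present, with what was taken out counted in, in percent of the starting material first charged, after Tuesday's
- target present, with what was taken out counted in, in percent of the starting material first charged, after Monday's

The target gained 5.6 points from 5.00 min to 10.0 min, then 3.1 points, so each step is 0.554 of the one before, as in a first-order lag. Summing that series gives a plateau near 48.6%. On 2 mM of starting material and 1.6 µM of catalyst, that is about 608 turnovers each. If a fresh dose carries the same charge, Tuesday's ends near 97.2%.

The weak link is the plateau, since it rests on scattered readings of a single column. So I reforge it by averaging the target with the starting material lost, which gives 35.1%, 41.5% and 44.5% at those times. The same series now gives 45.9% at 20 min and a plateau of 47.2%. That makes 589 the capacity, c of target at the plateau over c of free catalyst charged, the turnover number. By this reckoning waiting gains 1.3 points, less than the margin of 2 points, and I expect the same from Monday's, which leaves about 47.2%. Tuesday's adds a second charge, and I commit to 93.1%.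

The forecast says 46%, Tuesday's, 68% for Tuesday's and 47.5% for Monday's. For Tuesday's it scales the fresh dose by what remains, “Taking the rate as first order in starting material”, whereas I hold the capacity fixed.

The flask gives 45.4%, Tuesday's as best, 89.0% after Tuesday's and 45.7% after Monday's.

    starting material + free catalyst ⇌ catalyst intermediate A (K = 15000 M⁻¹, k = 12000 M⁻¹ s⁻¹, Ea = 18.0 kJ mol⁻¹, ΔH = 12.0 kJ mol⁻¹)
    coupling partner + catalyst intermediate A → free catalyst + target (k = 5700 M⁻¹ s⁻¹, Ea = 18.0 kJ mol⁻¹)
    second substrate + free catalyst ⇌ catalyst intermediate B (K = 790 M⁻¹, k = 2.20 × 10⁵ M⁻¹ s⁻¹, Ea = 22.0 kJ mol⁻¹, ΔH = −42.0 kJ mol⁻¹)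
    coupling partner + catalyst intermediate B → free catalyst + second product (k = 3600 M⁻¹ s⁻¹, Ea = 30.0 kJ mol⁻¹)
    starting material + catalyst intermediate B → spent catalyst (k = 8.00 M⁻¹ s⁻¹, Ea = 51.0 kJ mol⁻¹)
    free catalyst + added ligand ⇌ idle complex (K = 1.10 × 10⁵ M⁻¹, k = 3900 M⁻¹ s⁻¹, Ea = 23.0 kJ mol⁻¹, ΔH = −84.0 kJ mol⁻¹)
    (constants at 80 °C)

Second substrate holds catalyst as catalyst intermediate B, and starting material turns that into spent catalyst, which is part of the story: without that last step this flask reaches 93.7% instead of 45.4%. Spent catalyst in this flask stands at 99.5% of the catalyst charged at 20 min. In this flask the capacity reckons 47.2% for the fresh dose, and Tuesday's adds 44 points. On a neighbour flask like this one but with 0.0064 mM of free catalyst, it reckons 3.77 mM of target, more than the 2.0 mM charged, and that neighbour flask reaches 94.0% with coupling partner, its limiting reagent, at 0%.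

The data stem from a simulated flask with constants of no real substance; the scatter is artificial.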